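**Retrosynthetic overview**
1. Target 16 ⇐ acyclic tetraene-dial 14. The only ring is closed in the last step by an amine-catalysed dienamine Michael addition (formyl-bearing carbon onto the β-carbon of the α-branched enal), followed by proton transfer. This is the same C–C bond as in the presumed biogenesis from a udoteal-type precursor.
2. 14 ⇐ aldehyde 4 + aldehyde 10, by a one-pot formyl-olefination that builds the α-branched enal.
3. 4 ⇐ geranyl bromide 1 + acetal Grignard 2 (Cu-catalysed coupling, then hydrolysis).
4. 10 ⇐ allylic alcohol 8 (Claisen rearrangement) ⇐ 2-bromoallyl acetate 6 + dimethoxyacetaldehyde 7 (Nozaki–Hiyama–Kishi); 6 ⇐ 2,3-dibromopropene 5.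

Assumption: the facial selectivity of the (S)-diarylprolinol silyl ether in step 7 is taken from the usual steric-shielding model; it and the C7 protonation selectivity are predictions, not established results.

**Step 1**
Reactants: 1 geranyl bromide; 2 [2-(1,3-dioxan-2-yl)ethyl]magnesium bromide (commercial 0.5 M THF solution)
Product: 3 2-[(4E)-5,9-dimethyldeca-4,8-dien-1-yl]-1,3-dioxane
Conditions: Li2CuCl4 (3 mol %), THF, −30 → 0 °C
Reagents that add atoms: none
Why: Cu-catalysed (Kochi-type) allyl–alkyl cross-coupling of a primary alkyl Grignard with a primary allylic bromide proceeds by SN2 at the terminal carbon with retention of the (E)-olefin; no stereocentre is formed.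

**Step 2**
Reactants: 3 2-[(4E)-5,9-dimethyldeca-4,8-dien-1-yl]-1,3-dioxane
Product: 4 (5E)-6,10-dimethylundeca-5,9-dienal
Conditions: 2 M aq. HCl, THF, 40 °C
Reagents that add atoms: water, O
Why: acid-catalysed acetal hydrolysis; the trisubstituted olefins tolerate dilute acid at this temperature.

**Step 3**
Reactants: 5 2,3-dibromoprop-1-ene
Product: 6 2-bromoprop-2-en-1-yl acetate
Conditions: KOAc, DMF, rt
Reagents that add atoms: potassium acetate, CC(=O)[O-].[K+]
Why: SN2 displacement of the allylic bromide by acetate; the vinylic bromide is inert.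

**Step 4**
Reactants: 6 2-bromoprop-2-en-1-yl acetate; 7 2,2-dimethoxyacetaldehyde (dried from the commercial aqueous solution)
Product: 8 rac-3-hydroxy-4,4-dimethoxy-2-methylidenebutyl acetate
Conditions: CrCl2 (4 equiv), NiCl2 (2 mol %), DMF, rt; aq. work-up
Reagents that add atoms: none
Why: Nozaki–Hiyama–Kishi coupling; the alkenyl-Cr(III) species adds to the aldehyde and tolerates the acetate, and the racemic carbinol centre is destroyed in step 5.

**Step 5**
Reactants: 8 rac-3-hydroxy-4,4-dimethoxy-2-methylidenebutyl acetate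
Product: 10 (2Z)-4,4-dimethoxy-2-(3-oxopropyl)but-2-en-1-yl acetate, via allyl vinyl ether 9 (not isolated)
Conditions: ethyl vinyl ether (excess), Hg(OAc)2 (20 mol %), NaOAc, reflux; evaporate; toluene, sealed tube, 120 °C
Reagents that add atoms: ethyl vinyl ether, CCOC=C
Why: Hg(II)-catalysed transvinylation then Claisen rearrangement through a chair transition state (CH(OMe)2 equatorial) gives the trisubstituted olefin and the free aldehyde directly; the olefin geometry (mainly Z) does not matter because it is scrambled through the dienamine in step 7.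

**Step 6**
Reactants: 4 (5E)-6,10-dimethylundeca-5,9-dienal; 10 (2Z)-4,4-dimethoxy-2-(3-oxopropyl)but-2-en-1-yl acetate
Product: 14 [(2Z,6E,10E)-7-formyl-11,15-dimethyl-1-oxohexadeca-2,6,10,14-tetraen-3-yl]methyl acetate, via tert-butyl imine 11 (not isolated), via α-phosphono imine 12 (not isolated), via 2-aza-diene 13 (not isolated)
Conditions: t-BuNH2 (1.0 equiv), 4 Å MS, THF, rt; cannulate into LDA (2.0 equiv), THF, −78 °C; ClP(O)(OEt)2, −78 → −10 °C; 10, −78 °C → rt; aq. (CO2H)2, THF/hexane, rt
Reagents that add atoms: water, O; tert-butylamine, CC(C)(C)N (in 11–13 only); diethyl chlorophosphate, CCOP(=O)(Cl)OCC (in 12 only)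
Why: one-pot formyl-olefination (Horner–Wadsworth–Emmons reaction of the lithiated α-phosphono aldimine with the aldehyde) builds the α-branched enal; the weakly basic phosphonate anion spares the acetate, and mild acid hydrolysis of the aza-diene and the allylic acetal gives the thermodynamically preferred (6E)-enal and unmasks the second enal.

**Step 7**
Reactants: 14 [(2Z,6E,10E)-7-formyl-11,15-dimethyl-1-oxohexadeca-2,6,10,14-tetraen-3-yl]methyl acetate
Product: 16 [(3R)-2-formyl-3-[(2S,5E)-6,10-dimethyl-1-oxoundeca-5,9-dien-2-yl]cyclopent-1-en-1-yl]methyl acetate, via dienamine 15 (not isolated)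
Conditions: (S)-2-[diphenyl(trimethylsilyloxy)methyl]pyrrolidine (20 mol %), PhCO2H (20 mol %), CH2Cl2 (0.05 M), rt
Reagents that add atoms: (S)-2-[diphenyl(trimethylsilyloxy)methyl]pyrrolidine, C[Si](C)(C)OC(c1ccccc1)(c1ccccc1)[C@@H]1CCCN1 (catalyst; its atoms are in 15 only)
Why: Proposed new method: the bulky secondary amine should condense only with the unhindered β,β-disubstituted enal, and the α-carbon of dienamine 15 then adds 5-exo to the β-carbon of the tethered α-branched enal on the face anti to the CPh2OTMS group through a compact, hetero-Diels–Alder-like (enal s-cis) transition state, which sets ring C3 as R; the resulting cis-fused amino-dihydropyran-like enol intermediate is protonated at the side-chain α-carbon on its convex face (ring-fusion H and new H cis), which sets C2' as S, and dienamine–iminium equilibration with hydrolysis returns the ring double bond into conjugation; the closest known reactions are the dienamine-mediated intramolecular Rauhut–Currier-type cyclisation of 3-methylocta-2,6-dienedials to 2-methyl-5-(2-oxoethyl)cyclopentenecarbaldehydes and the intramolecular enamine additions to 2-alkyl enals used for iridoids.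

**Compound list**
1 | geranyl bromide, (2E)-1-bromo-3,7-dimethylocta-2,6-diene | CC(C)=CCC/C(C)=C/CBr | starting material
2 | [2-(1,3-dioxan-2-yl)ethyl]magnesium bromide | Br[Mg]CCC1OCCCO1 | starting material
3 | 2-[(4E)-5,9-dimethyldeca-4,8-dien-1-yl]-1,3-dioxane | CC(C)=CCC/C(C)=C/CCCC1OCCCO1 | intermediate
4 | (5E)-6,10-dimethylundeca-5,9-dienal | CC(C)=CCC/C(C)=C/CCCC=O | intermediate
5 | 2,3-dibromoprop-1-ene | C=C(Br)CBr | starting material
6 | 2-bromoprop-2-en-1-yl acetate | CC(=O)OCC(Br)=C | intermediate
7 | 2,2-dimethoxyacetaldehyde | COC(OC)C=O | starting material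
8 | rac-3-hydroxy-4,4-dimethoxy-2-methylidenebutyl acetate | CC(=O)OCC(=C)C(O)C(OC)OC | intermediate
9 | rac-3-(ethenyloxy)-4,4-dimethoxy-2-methylidenebutyl acetate (allyl vinyl ether, not isolated) | CC(=O)OCC(=C)C(OC=C)C(OC)OC | intermediate
10 | (2Z)-4,4-dimethoxy-2-(3-oxopropyl)but-2-en-1-yl acetate | CC(=O)OC/C(CCC=O)=C\C(OC)OC | intermediate
11 | (1E,5E)-N-tert-butyl-6,10-dimethylundeca-5,9-dien-1-imine (not isolated) | CC(C)=CCC/C(C)=C/CCC/C=N/C(C)(C)C | intermediate
12 | diethyl [(5E)-1-(tert-butylimino)-6,10-dimethylundeca-5,9-dien-2-yl]phosphonate, racemic, present as its lithium aza-enolate (not isolated) | CCOP(=O)(OCC)C(CC/C=C(\C)CCC=C(C)C)/C=N/C(C)(C)C | intermediate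
13 | [(2Z,6E,10E)-7-[(E)-(tert-butylimino)methyl]-1,1-dimethoxy-11,15-dimethylhexadeca-2,6,10,14-tetraen-3-yl]methyl acetate (not isolated) | CC(=O)OC/C(CC/C=C(/C=N/C(C)(C)C)\CC/C=C(\C)CCC=C(C)C)=C\C(OC)OC | intermediate
14 | [(2Z,6E,10E)-7-formyl-11,15-dimethyl-1-oxohexadeca-2,6,10,14-tetraen-3-yl]methyl acetate | CC(=O)OC/C(CC/C=C(/C=O)\CC/C=C(\C)CCC=C(C)C)=C\C=O | intermediate
15 | (1E,3E)-dienamine of the C1 aldehyde of 14 with (S)-2-[diphenyl(trimethylsilyloxy)methyl]pyrrolidine, N–CH=CH–C(CH2OAc)=CH–CH2–CH=C(CHO)–chain (not isolated) | CC(=O)OC/C(=C/C/C=C(/C=O)\CC/C=C(\C)CCC=C(C)C)/C=C/N1CCC[C@H]1C(c1ccccc1)(c1ccccc1)O[Si](C)(C)C | intermediate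
16 | [(3R)-2-formyl-3-[(2S,5E)-6,10-dimethyl-1-oxoundeca-5,9-dien-2-yl]cyclopent-1-en-1-yl]methyl acetate | CC(=O)OCC1=C(C=O)[C@@H]([C@@H](C=O)CC/C=C(\C)CCC=C(C)C)CC1 | target

**Totals**
Total step count: 7. Longest linear sequence: 5 steps (5 → 6 → 8 → 10 → 14 → 16, steps 3–7).

**Three steps most likely to fail, with fallbacks**

Step 7 (reactivity of the α-branched enal, sense of induction, and the protonation that sets the side-chain α-centre). The fallback sets out from 14 and returns at 16. It gives up the one-pot catalytic cascade for a stoichiometric, stepwise ring closure. Compound 14 is condensed with one equivalent of the same (S)-prolinol silyl ether over 4 Å sieves in toluene, so that the dienamine closes by an intramolecular enamine–enal hetero-Diels–Alder reaction (the iridoid-type cycloaddition) to the isolable cis-fused amino-dihydropyran N,O-acetal F1. Here the side-chain α-carbon is still an enol-ether carbon inside a rigid bicycle. F1 is then protonolysed separately with a hindered acid (pivalic acid, wet THF, −40 °C), so that the proton is delivered to the convex face under kinetic control before the aminal opens and the ring double bond moves into conjugation, giving 16.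

Step 6 (olefination of a hindered α-substituted phosphonate anion with an enolisable, multifunctional aldehyde). The fallback sets out from 4 and returns at 14. It replaces the phosphono-imine olefination by a Wittig reaction of a stabilised ylide. Aldehyde 4 is α-chlorinated (NCS, pyrrolidine cat., CH2Cl2) to 2-chloro-6,10-dimethylundeca-5,9-dienal F2. PPh3 with catalytic NaI in MeCN gives the α-formyl phosphonium chloride F3, and aqueous NaOH gives the stabilised α-formyl ylide F4. F4 reacts with aldehyde 10 in toluene at 90 °C, leaving the acetate and acetal untouched, to give the (E)-enal dimethyl acetal F5. Aqueous oxalic acid then releases 14.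

Step 4 (β-acetoxy alkenyl-chromium species; anhydrous glyoxal monoacetal needed). The fallback sets out from 7 and returns at 8. It uses a Morita–Baylis–Hillman route that runs directly on the commercial aqueous solution of 7. Methyl acrylate with DABCO in dioxane/water gives the adduct methyl 2-(1-hydroxy-2,2-dimethoxyethyl)prop-2-enoate F6. DIBAL-H (CH2Cl2, −78 °C) reduces the ester to the 2-methylidene-1,3-diol F7. Selective acetylation of the primary hydroxyl (AcCl, 2,4,6-collidine, −78 °C) gives 8.

**Further compounds**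
F1 | step 7 | [4-[(3E)-4,8-dimethylnona-3,7-dien-1-yl]-1-[(2S)-2-[diphenyl(trimethylsilyloxy)methyl]pyrrolidin-1-yl]-1,4a,5,7a-tetrahydrocyclopenta[c]pyran-7-yl]methyl acetate, cis-fused (H-4a and H-7a cis), amino group on the same face as H-7a | CC(=O)OCC1=CC[C@@H]2C(CC/C=C(\C)CCC=C(C)C)=CO[C@@H](N3CCC[C@H]3C(c3ccccc3)(c3ccccc3)O[Si](C)(C)C)[C@H]12
F2 | step 6 | rac-(5E)-2-chloro-6,10-dimethylundeca-5,9-dienal | CC(C)=CCC/C(C)=C/CCC(Cl)C=O
F3 | step 6 | rac-[(5E)-6,10-dimethyl-1-oxoundeca-5,9-dien-2-yl]triphenylphosphonium chloride | CC(C)=CCC/C(C)=C/CCC(C=O)[P+](c1ccccc1)(c1ccccc1)c1ccccc1.[Cl-]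
F4 | step 6 | (5E)-6,10-dimethyl-2-(triphenyl-λ5-phosphanylidene)undeca-5,9-dienal | CC(C)=CCC/C(C)=C/CCC(C=O)=P(c1ccccc1)(c1ccccc1)c1ccccc1
F5 | step 6 | [(2Z,6E,10E)-7-formyl-1,1-dimethoxy-11,15-dimethylhexadeca-2,6,10,14-tetraen-3-yl]methyl acetate | CC(=O)OC/C(CC/C=C(/C=O)\CC/C=C(\C)CCC=C(C)C)=C\C(OC)OC
F6 | step 4 | rac-methyl 2-(1-hydroxy-2,2-dimethoxyethyl)prop-2-enoate | COC(=O)C(=C)C(O)C(OC)OC
F7 | step 4 | rac-4,4-dimethoxy-2-methylidenebutane-1,3-diol | OCC(=C)C(O)C(OC)OC
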